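Ring B is cut at C9–C10 and ring A is carried as an aromatic 2,4-dimethylphenol: its oxygen is the future C3 and lies para to C10, and C4 and C10 already hold their methyl groups. In one operation a chiral ammonium phenoxide attacks through C10 the C9 carbon of an (E)-4-oxo-enoate tethered to C5, which closes ring B, turns ring A into a cross-conjugated dienone and sets C10 and C9. The precursor is ethyl (E)-6-(3-hydroxy-2,6-dimethylphenyl)-4-oxohex-2-enoate. Ring A is then reduced, gem-dimethylated and brominated, C8 becomes the C7=C8 methyl alkene, and C12 is extended to the vinyl carbinol.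

Key step: step 7

Remark: labdane atom labels are used (C3 bears Br, C10 the angular methyl, C13 the carbinol). The target SMILES corresponds to (3R,5S,9S,10S,13R), with the C9 side chain trans to the C10 methyl, and the route is aimed at exactly this isomer.

**Route**

Step 1
Reactants: 1 2-bromo-1,3-dimethylbenzene
Product: 2 2-bromo-1,3-dimethyl-4-nitrobenzene
Conditions: HNO3 (1.05 equiv), H2SO4, 0 → 10 °C
Reagents that add atoms: nitric acid, O[N+](=O)[O-]
Why: Electrophilic aromatic nitration, which should go to C4 because that position is ortho to one methyl group and para to the other.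

Step 2
Reactants: 2 2-bromo-1,3-dimethyl-4-nitrobenzene
Product: 3 3-bromo-2,4-dimethylaniline
Conditions: H2 (1 atm), sulfided 5% Pt/C, EtOAc, 25 °C
Reagents that add atoms: none
Why: Catalytic hydrogenation of the nitro group over a sulfided platinum catalyst, chosen because it leaves aryl bromides intact.

Step 3
Reactants: 3 3-bromo-2,4-dimethylaniline
Product: 5 3-bromo-2,4-dimethylphenol, via 3-bromo-2,4-dimethylbenzenediazonium hydrogensulfate 4 (not isolated)
Conditions: NaNO2, aq H2SO4, 0 °C; then into boiling aq H2SO4 under toluene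
Reagents that add atoms: water, O; sodium nitrite, O=N[O-].[Na+] (its nitrogen stays only in 4)
Why: Diazotisation followed by thermal hydrolysis of the arenediazonium salt, which exchanges NH2 for OH without touching the bromide.

Step 4
Reactants: 5 3-bromo-2,4-dimethylphenol; 6 allyl alcohol (prop-2-en-1-ol)
Product: 7 3-(3-hydroxy-2,6-dimethylphenyl)propanal
Conditions: Pd(OAc)2 (5 mol %), P(t-Bu)3·HBF4 (10 mol %), NaHCO3, Bu4NCl, DMF, 90 °C
Reagents that add atoms: none
Why: Heck arylation of an allylic alcohol, in which the aryl group adds to the terminal carbon and β-hydride elimination toward the carbinol gives the enol and hence the aldehyde, the bulky electron-rich phosphine being chosen for the di-ortho-substituted bromide.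

Step 5
Reactants: 7 3-(3-hydroxy-2,6-dimethylphenyl)propanal; 8 ethyl propiolate
Product: 9 ethyl 4-hydroxy-6-(3-hydroxy-2,6-dimethylphenyl)hex-2-ynoate (racemic at the carbinol)
Conditions: LiN(SiMe3)2 (2.5 equiv), 8 (1.5 equiv), THF, −78 °C; AcOH at −78 °C
Reagents that add atoms: none
Why: 1,2-Addition of a lithium acetylide to an aldehyde, with one equivalent of base spent on the phenol and no need to control the carbinol centre because it is oxidised in the next step.

Step 6
Reactants: 9 ethyl 4-hydroxy-6-(3-hydroxy-2,6-dimethylphenyl)hex-2-ynoate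
Product: 10 ethyl (E)-6-(3-hydroxy-2,6-dimethylphenyl)-4-oxohex-2-enoate
Conditions: RuCl(indenyl)(PPh3)2 (3 mol %), In(OTf)3 (3 mol %), camphorsulfonic acid (5 mol %), THF, 65 °C
Reagents that add atoms: none
Why: Ruthenium-catalysed redox isomerisation of a propargylic alcohol to the (E)-enone, run without base so that the free phenol cannot cyclise prematurely and without stereocontrol.

Step 7
Reactants: 10 ethyl (E)-6-(3-hydroxy-2,6-dimethylphenyl)-4-oxohex-2-enoate
Product: 11 ethyl 2-[(1R,8aS)-5,8a-dimethyl-2,6-dioxo-1,2,3,4,6,8a-hexahydronaphthalen-1-yl]acetate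
Conditions: N-(9-anthracenylmethyl)cinchonidinium chloride (10 mol %), Cs2CO3 (1.5 equiv, solid), toluene/CHCl3 (7:3, 0.02 M), −40 °C; AcOH at −40 °C
Reagents that add atoms: none
Why: Proposed new method: the phenoxide of 10, held as an ion pair with the chiral ammonium cation, should add through its para carbon C10 to C9 (β to the ester) of the (E)-enoate, after which the ester enolate is protonated; the closest known reactions are intramolecular alkylative and Michael para-dearomatisations of phenols that give spiro-cyclohexadienones, including catalytic asymmetric versions. Ring B closes in the 6-exo-trig mode, because the 7-endo attack at C11 would place a trans alkene inside the forming ring. C10 is set by the cation, which must shield one arene face while bridging the phenoxide oxygen and the emerging enolate oxygen. C9 follows from the compact transition state in which the acrylate lies over ring A, which puts CH2CO2Et trans to the C10 methyl; the cold acidic quench is meant to keep this kinetic outcome although C9 stays epimerisable through the C8 ketone. The step needs C- over O-attack (the oxygen is meta to the tether and cannot reach C9) and para over ortho attack (C4 would also give a six-membered ring, but only the less stable linearly conjugated dienone, and a loose ammonium ion pair favours the para carbon). Rearomatisation by tautomerisation is excluded because C4 and C10 both carry methyl groups.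

Step 8
Reactants: 11 ethyl 2-[(1R,8aS)-5,8a-dimethyl-2,6-dioxo-1,2,3,4,6,8a-hexahydronaphthalen-1-yl]acetate
Product: 12 ethyl 2-[(1R,8aS)-2,2-(ethylenedioxy)-5,8a-dimethyl-6-oxo-1,2,3,4,6,8a-hexahydronaphthalen-1-yl]acetate (C8 dioxolane of 11)
Conditions: (TMSOCH2)2, TMSOTf (5 mol %), CH2Cl2, −78 → −40 °C
Reagents that add atoms: 1,2-bis(trimethylsilyloxy)ethane, C[Si](C)(C)OCCO[Si](C)(C)C
Why: TMSOTf-catalysed ketalisation, selective for the saturated C8 ketone over the cross-conjugated dienone carbonyl, which also locks C9 against enolisation.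

Step 9
Reactants: 12 (C8 dioxolane dienone)
Product: 13 ethyl 2-[(1R,8aS)-2,2-(ethylenedioxy)-5,8a-dimethyl-6-oxo-1,2,3,4,6,7,8,8a-octahydronaphthalen-1-yl]acetate
Conditions: H2 (1 atm), RhCl(PPh3)3 (5 mol %), benzene/EtOH, 25 °C
Reagents that add atoms: none
Why: Homogeneous hydrogenation with RhCl(PPh3)3, which reduces the disubstituted C1=C2 bond of a cross-conjugated dienone and leaves the tetrasubstituted C4=C5 enone alone.

Step 10
Reactants: 13 (C4=C5 enone)
Product: 14 ethyl 2-[(1R,8aS)-2,2-(ethylenedioxy)-5,5,8a-trimethyl-6-oxo-1,2,3,5,6,7,8,8a-octahydronaphthalen-1-yl]acetate (C5=C6 alkene)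
Conditions: KOt-Bu (1.5 equiv), MeI (3 equiv), t-BuOH/THF, 0 → 25 °C
Reagents that add atoms: iodomethane, CI
Why: Deconjugative α-alkylation of the enone through its extended dienolate, which is methylated at C4 and leaves the C5=C6 alkene, while the ketal shields C8 and the ester is too weakly acidic to compete.

Step 11
Reactants: 14 (4,4-dimethyl C3 ketone)
Product: 15 ethyl 2-[(1R,8aS)-2,2-(ethylenedioxy)-5,5,8a-trimethyl-6-{[(trifluoromethyl)sulfonyl]oxy}-1,2,3,5,8,8a-hexahydronaphthalen-1-yl]acetate (C2=C3 enol triflate)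
Conditions: KN(SiMe3)2 (1.1 equiv), PhNTf2, THF, −78 °C
Reagents that add atoms: N-phenylbis(trifluoromethanesulfonimide), O=S(=O)(N(c1ccccc1)S(=O)(=O)C(F)(F)F)C(F)(F)F
Why: Kinetic enolate formation and O-triflation, regiochemically unambiguous because C2 carries the only α-hydrogens of the C3 ketone.

Step 12
Reactants: 15 (C2=C3 enol triflate)
Product: 16 ethyl 2-[(1R,8aS)-6-bromo-2,2-(ethylenedioxy)-5,5,8a-trimethyl-1,2,3,5,8,8a-hexahydronaphthalen-1-yl]acetate (C2=C3 alkenyl bromide, C5=C6 alkene)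
Conditions: Ni(cod)2 (10 mol %), LiBr (2 equiv), DMA/THF (1:3), 25 °C
Reagents that add atoms: lithium bromide, [Li+].[Br-]
Why: Nickel-catalysed triflate-to-halide exchange of an enol triflate (oxidative addition to zerovalent nickel, anion exchange, reductive elimination), which gives the alkenyl bromide without ionising the neopentyl C3 position.

Step 13
Reactants: 16 (bromodiene)
Product: 17 ethyl 2-[(1R,4aS,6R,8aR)-6-bromo-2,2-(ethylenedioxy)-5,5,8a-trimethyldecahydronaphthalen-1-yl]acetate
Conditions: Mn(dpm)3 (20 mol %), PhSiH3 (4 equiv), t-BuOOH (4 equiv), i-PrOH, 25 °C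
Reagents that add atoms: none
Why: Metal-hydride hydrogen-atom-transfer (Mukaiyama-type) hydrogenation, which reduces alkenyl halides to alkyl halides: hydrogen atoms add to C2 and C6, and the C3 and C5 radicals are then quenched on the face opposite the axial C10 and C4 methyls, giving equatorial bromine at C3 and the trans ring fusion at C5.

Step 14
Reactants: 17 (C8 dioxolane)
Product: 18 ethyl 2-[(1R,4aS,6R,8aR)-6-bromo-5,5,8a-trimethyl-2-oxodecahydronaphthalen-1-yl]acetate
Conditions: PPTS (20 mol %), acetone/H2O (10:1), 50 °C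
Reagents that add atoms: water, O
Why: Mildly acidic ketal hydrolysis, under which enolisation toward C9 should be slow because the equatorial C9–H is poorly aligned with the carbonyl.

Step 15
Reactants: 18 (C8 ketone)
Product: 19 ethyl 2-[(1R,4aS,6R,8aR)-6-bromo-5,5,8a-trimethyl-2-{[(trifluoromethyl)sulfonyl]oxy}-1,4,4a,5,6,7,8,8a-octahydronaphthalen-1-yl]acetate (C7=C8 enol triflate)
Conditions: KN(SiMe3)2 (1.05 equiv) added to 18 and PhNTf2, THF, −78 °C
Reagents that add atoms: N-phenylbis(trifluoromethanesulfonimide), O=S(=O)(N(c1ccccc1)S(=O)(=O)C(F)(F)F)C(F)(F)F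
Why: Kinetic deprotonation at the less hindered C7 methylene instead of the tertiary C9–H, with in-situ O-triflation, gives the C7=C8 enol triflate and leaves C9 untouched.

Step 16
Reactants: 19 (C7=C8 enol triflate)
Product: 20 ethyl 2-[(1S,4aS,6R,8aS)-6-bromo-2,5,5,8a-tetramethyl-1,4,4a,5,6,7,8,8a-octahydronaphthalen-1-yl]acetate
Conditions: Pd(PPh3)4 (5 mol %), Me2Zn (2 equiv), THF, 0 → 50 °C
Reagents that add atoms: dimethylzinc, C[Zn]C
Why: Negishi cross-coupling of the enol triflate, in which zerovalent palladium inserts into the C–OTf bond much faster than into the secondary alkyl bromide and Me2Zn does not attack the ester.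

Step 17
Reactants: 20 (ethyl ester)
Product: 21 2-[(1S,4aS,6R,8aS)-6-bromo-2,5,5,8a-tetramethyl-1,4,4a,5,6,7,8,8a-octahydronaphthalen-1-yl]acetaldehyde
Conditions: i-Bu2AlH (1.1 equiv), CH2Cl2, −78 °C; Rochelle salt
Reagents that add atoms: none
Why: Partial reduction of the ester with i-Bu2AlH at low temperature, where the aluminium hemiacetal survives until work-up.

Step 18
Reactants: 21 (C12 aldehyde)
Product: 22 ethyl (2E)-4-[(1S,4aS,6R,8aS)-6-bromo-2,5,5,8a-tetramethyl-1,4,4a,5,6,7,8,8a-octahydronaphthalen-1-yl]-2-methylbut-2-enoate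
Conditions: Ph3P=C(CH3)CO2Et (1.5 equiv), toluene, 80 °C
Reagents that add atoms: ethyl 2-(triphenylphosphoranylidene)propanoate, CCOC(=O)C(C)=P(c1ccccc1)(c1ccccc1)c1ccccc1
Why: Wittig olefination with a stabilised ylide, which should give the (E)-trisubstituted enoate.

Step 19
Reactants: 22 ((E)-enoate)
Product: 23 (2E)-4-[(1S,4aS,6R,8aS)-6-bromo-2,5,5,8a-tetramethyl-1,4,4a,5,6,7,8,8a-octahydronaphthalen-1-yl]-2-methylbut-2-en-1-ol
Conditions: i-Bu2AlH (2.5 equiv), CH2Cl2, −78 → 0 °C
Reagents that add atoms: none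
Why: 1,2-Reduction of the conjugated ester with i-Bu2AlH to the allylic alcohol with retention of the alkene geometry.

Step 20
Reactants: 23 ((E)-allylic alcohol)
Product: 24 [(2S,3S)-3-{[(1S,4aS,6R,8aS)-6-bromo-2,5,5,8a-tetramethyl-1,4,4a,5,6,7,8,8a-octahydronaphthalen-1-yl]methyl}-2-methyloxiran-2-yl]methanol
Conditions: Ti(Oi-Pr)4 (10 mol %), L-(+)-diethyl tartrate (12 mol %), t-BuOOH, 4 Å molecular sieves, CH2Cl2, −20 °C
Reagents that add atoms: tert-butyl hydroperoxide, CC(C)(C)OO
Why: Sharpless asymmetric epoxidation, in which the L-(+)-tartrate complex delivers oxygen to the alkene face that gives the (2S,3S)-epoxide, so C13 is set by the reagent and the isolated C7=C8 alkene is not touched.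

Step 21
Reactants: 24 (epoxy alcohol)
Product: 25 (2R)-4-[(1S,4aS,6R,8aS)-6-bromo-2,5,5,8a-tetramethyl-1,4,4a,5,6,7,8,8a-octahydronaphthalen-1-yl]-2-methylbutane-1,2-diol
Conditions: LiAlH4 (1.5 equiv), THF, 0 °C
Reagents that add atoms: none
Why: Regioselective hydride opening of a 2-methyl-2,3-epoxy alcohol at the less substituted carbon C12, which leaves the C13–O bond and its configuration intact and gives the (13R)-1,2-diol, the hindered equatorial bromide being expected to survive at 0 °C.

Step 22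
Reactants: 25 (1,2-diol)
Product: 26 (2R)-4-[(1S,4aS,6R,8aS)-6-bromo-2,5,5,8a-tetramethyl-1,4,4a,5,6,7,8,8a-octahydronaphthalen-1-yl]-2-hydroxy-2-methylbutanal
Conditions: SO3·pyridine, DMSO, i-Pr2NEt, CH2Cl2, 0 °C
Reagents that add atoms: none
Why: Parikh–Doering oxidation, which converts the primary alcohol to the aldehyde while the tertiary alcohol cannot be oxidised and the diol is not cleaved.

Step 23
Reactants: 26 (α-hydroxy aldehyde)
Product: 27 (3R)-5-[(1S,4aS,6R,8aS)-6-bromo-2,5,5,8a-tetramethyl-1,4,4a,5,6,7,8,8a-octahydronaphthalen-1-yl]-3-methylpent-1-en-3-ol (target)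
Conditions: Ph3PCH3Br (3.5 equiv), KOt-Bu (3.3 equiv), THF, 0 °C
Reagents that add atoms: methyltriphenylphosphonium bromide, C[P+](c1ccccc1)(c1ccccc1)c1ccccc1.[Br-]
Why: Wittig methylenation with excess ylide (one equivalent is taken up by the tertiary hydroxyl), which completes the vinyl group without affecting C13.

**Compound list**

1 | 2-bromo-1,3-dimethylbenzene | Cc1cccc(C)c1Br | starting material
2 | 2-bromo-1,3-dimethyl-4-nitrobenzene | Cc1ccc([N+](=O)[O-])c(C)c1Br | intermediate
3 | 3-bromo-2,4-dimethylaniline | Cc1ccc(N)c(C)c1Br | intermediate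
4 | 3-bromo-2,4-dimethylbenzenediazonium hydrogensulfate | Cc1ccc([N+]#N)c(C)c1Br.OS(=O)(=O)[O-] | intermediate (not isolated)
5 | 3-bromo-2,4-dimethylphenol | Cc1ccc(O)c(C)c1Br | intermediate
6 | allyl alcohol | C=CCO | starting material
7 | 3-(3-hydroxy-2,6-dimethylphenyl)propanal | O=CCCc1c(C)ccc(O)c1C | intermediate
8 | ethyl propiolate | C#CC(=O)OCC | starting material
9 | ethyl 4-hydroxy-6-(3-hydroxy-2,6-dimethylphenyl)hex-2-ynoate (racemic) | CCOC(=O)C#CC(O)CCc1c(C)ccc(O)c1C | intermediate
10 | ethyl (E)-6-(3-hydroxy-2,6-dimethylphenyl)-4-oxohex-2-enoate | CCOC(=O)/C=C/C(=O)CCc1c(C)ccc(O)c1C | intermediate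
11 | ethyl 2-[(1R,8aS)-5,8a-dimethyl-2,6-dioxo-1,2,3,4,6,8a-hexahydronaphthalen-1-yl]acetate | CCOC(=O)C[C@H]1C(=O)CCC2=C(C)C(=O)C=C[C@]21C | intermediate
12 | ethyl 2-[(1R,8aS)-2,2-(ethylenedioxy)-5,8a-dimethyl-6-oxo-1,2,3,4,6,8a-hexahydronaphthalen-1-yl]acetate | CCOC(=O)C[C@H]1C2(OCCO2)CCC3=C(C)C(=O)C=C[C@]31C | intermediate
13 | ethyl 2-[(1R,8aS)-2,2-(ethylenedioxy)-5,8a-dimethyl-6-oxo-1,2,3,4,6,7,8,8a-octahydronaphthalen-1-yl]acetate | CCOC(=O)C[C@H]1C2(OCCO2)CCC3=C(C)C(=O)CC[C@]31C | intermediate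
14 | ethyl 2-[(1R,8aS)-2,2-(ethylenedioxy)-5,5,8a-trimethyl-6-oxo-1,2,3,5,6,7,8,8a-octahydronaphthalen-1-yl]acetate | CCOC(=O)C[C@H]1C2(OCCO2)CC=C3C(C)(C)C(=O)CC[C@]31C | intermediate
15 | ethyl 2-[(1R,8aS)-2,2-(ethylenedioxy)-5,5,8a-trimethyl-6-{[(trifluoromethyl)sulfonyl]oxy}-1,2,3,5,8,8a-hexahydronaphthalen-1-yl]acetate | CCOC(=O)C[C@H]1C2(OCCO2)CC=C3C(C)(C)C(OS(=O)(=O)C(F)(F)F)=CC[C@]31C | intermediate
16 | ethyl 2-[(1R,8aS)-6-bromo-2,2-(ethylenedioxy)-5,5,8a-trimethyl-1,2,3,5,8,8a-hexahydronaphthalen-1-yl]acetate | CCOC(=O)C[C@H]1C2(OCCO2)CC=C3C(C)(C)C(Br)=CC[C@]31C | intermediate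
17 | ethyl 2-[(1R,4aS,6R,8aR)-6-bromo-2,2-(ethylenedioxy)-5,5,8a-trimethyldecahydronaphthalen-1-yl]acetate | CCOC(=O)C[C@H]1C2(OCCO2)CC[C@@H]3C(C)(C)[C@H](Br)CC[C@]31C | intermediate
18 | ethyl 2-[(1R,4aS,6R,8aR)-6-bromo-5,5,8a-trimethyl-2-oxodecahydronaphthalen-1-yl]acetate | CCOC(=O)C[C@H]1C(=O)CC[C@@H]2C(C)(C)[C@H](Br)CC[C@]21C | intermediate
19 | ethyl 2-[(1R,4aS,6R,8aR)-6-bromo-5,5,8a-trimethyl-2-{[(trifluoromethyl)sulfonyl]oxy}-1,4,4a,5,6,7,8,8a-octahydronaphthalen-1-yl]acetate | CCOC(=O)C[C@H]1C(OS(=O)(=O)C(F)(F)F)=CC[C@@H]2C(C)(C)[C@H](Br)CC[C@]21C | intermediate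
20 | ethyl 2-[(1S,4aS,6R,8aS)-6-bromo-2,5,5,8a-tetramethyl-1,4,4a,5,6,7,8,8a-octahydronaphthalen-1-yl]acetate | CCOC(=O)C[C@H]1C(C)=CC[C@@H]2C(C)(C)[C@H](Br)CC[C@]21C | intermediate
21 | 2-[(1S,4aS,6R,8aS)-6-bromo-2,5,5,8a-tetramethyl-1,4,4a,5,6,7,8,8a-octahydronaphthalen-1-yl]acetaldehyde | O=CC[C@H]1C(C)=CC[C@@H]2C(C)(C)[C@H](Br)CC[C@]21C | intermediate
22 | ethyl (2E)-4-[(1S,4aS,6R,8aS)-6-bromo-2,5,5,8a-tetramethyl-1,4,4a,5,6,7,8,8a-octahydronaphthalen-1-yl]-2-methylbut-2-enoate | CCOC(=O)/C(C)=C/C[C@H]1C(C)=CC[C@@H]2C(C)(C)[C@H](Br)CC[C@]21C | intermediate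
23 | (2E)-4-[(1S,4aS,6R,8aS)-6-bromo-2,5,5,8a-tetramethyl-1,4,4a,5,6,7,8,8a-octahydronaphthalen-1-yl]-2-methylbut-2-en-1-ol | OC/C(C)=C/C[C@H]1C(C)=CC[C@@H]2C(C)(C)[C@H](Br)CC[C@]21C | intermediate
24 | [(2S,3S)-3-{[(1S,4aS,6R,8aS)-6-bromo-2,5,5,8a-tetramethyl-1,4,4a,5,6,7,8,8a-octahydronaphthalen-1-yl]methyl}-2-methyloxiran-2-yl]methanol | OC[C@]1(C)O[C@H]1C[C@H]2C(C)=CC[C@@H]3C(C)(C)[C@H](Br)CC[C@]32C | intermediate
25 | (2R)-4-[(1S,4aS,6R,8aS)-6-bromo-2,5,5,8a-tetramethyl-1,4,4a,5,6,7,8,8a-octahydronaphthalen-1-yl]-2-methylbutane-1,2-diol | OC[C@](C)(O)CC[C@H]1C(C)=CC[C@@H]2C(C)(C)[C@H](Br)CC[C@]21C | intermediate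
26 | (2R)-4-[(1S,4aS,6R,8aS)-6-bromo-2,5,5,8a-tetramethyl-1,4,4a,5,6,7,8,8a-octahydronaphthalen-1-yl]-2-hydroxy-2-methylbutanal | O=C[C@](C)(O)CC[C@H]1C(C)=CC[C@@H]2C(C)(C)[C@H](Br)CC[C@]21C | intermediate
27 | (3R)-5-[(1S,4aS,6R,8aS)-6-bromo-2,5,5,8a-tetramethyl-1,4,4a,5,6,7,8,8a-octahydronaphthalen-1-yl]-3-methylpent-1-en-3-ol | C=C[C@](C)(O)CC[C@H]1C(C)=CC[C@@H]2C(C)(C)[C@H](Br)CC[C@]21C | target

**Step count**

Total steps: 23. Longest linear sequence: 23 steps (1 → 27); allyl alcohol and ethyl propiolate enter as purchased reagents.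

**Steps most likely to fail**

1. Step 7. The addition gives up the aromaticity of ring A and is expected to be only modestly downhill, so it may reverse by retro-Michael cleavage with rearomatisation, which would also erode the enantiomeric purity. The ion pair may discriminate the arene faces poorly, attack may occur at the ortho carbon C4, and C9 may epimerise before the quench. If the sense of induction is opposite, the pseudo-enantiomeric cinchoninium salt would be used.

2. Step 13. Hydrogen-atom transfer may stall at the hindered C5=C6 alkene, flanked by two quaternary carbons, or the C3 radical may lose bromine instead of picking up hydrogen. The fallback separates the two reductions. Setting out from 14, hydrogenation over Pd/C (H2, 4 atm, EtOAc) should add hydrogen to C5=C6 from the face opposite the C10 methyl and give the trans-fused ketone ethyl 2-[(1R,4aS,8aR)-2,2-(ethylenedioxy)-5,5,8a-trimethyl-6-oxodecahydronaphthalen-1-yl]acetate F1. Condensation with 1,2-bis(tert-butyldimethylsilyl)hydrazine (Sc(OTf)3 cat.) would give the N-silyl hydrazone ethyl 2-[(1R,4aS,8aR)-6-{2-[tert-butyl(dimethyl)silyl]hydrazinylidene}-2,2-(ethylenedioxy)-5,5,8a-trimethyldecahydronaphthalen-1-yl]acetate F2. CuBr2 and Et3N in MeOH would convert it to the geminal dibromide ethyl 2-[(1R,4aS,8aR)-6,6-dibromo-2,2-(ethylenedioxy)-5,5,8a-trimethyldecahydronaphthalen-1-yl]acetate F3. Bu3SnH (1.0 equiv, Et3B/air, −78 °C) would remove one bromine through the same C3 radical, with hydrogen again arriving trans to the axial C4 methyl, and rejoin the route at 17.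

3. Step 4. Oxidative addition to the electron-rich, di-ortho-substituted bromide may be slow, and β-hydride elimination may run toward the benzylic side and give the cinnamyl alcohol instead of the aldehyde. The fallback builds the same C–C bond by cross-coupling of an alkylborane. Setting out from 5, hydroboration of acrolein diethyl acetal with 9-BBN and B-alkyl Suzuki–Miyaura coupling (Pd(OAc)2, SPhos, K3PO4, THF/H2O, 65 °C) should give 3-(3,3-diethoxypropyl)-2,4-dimethylphenol F4. Mild acid (1 M HCl, THF) would release the aldehyde and rejoin the route at 7.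

**Further compounds**

F1 | step 13 | ethyl 2-[(1R,4aS,8aR)-2,2-(ethylenedioxy)-5,5,8a-trimethyl-6-oxodecahydronaphthalen-1-yl]acetate | CCOC(=O)C[C@H]1C2(OCCO2)CC[C@@H]3C(C)(C)C(=O)CC[C@]31C
F2 | step 13 | ethyl 2-[(1R,4aS,8aR)-6-{2-[tert-butyl(dimethyl)silyl]hydrazinylidene}-2,2-(ethylenedioxy)-5,5,8a-trimethyldecahydronaphthalen-1-yl]acetate | CCOC(=O)C[C@H]1C2(OCCO2)CC[C@@H]3C(C)(C)C(=NN[Si](C)(C)C(C)(C)C)CC[C@]31C
F3 | step 13 | ethyl 2-[(1R,4aS,8aR)-6,6-dibromo-2,2-(ethylenedioxy)-5,5,8a-trimethyldecahydronaphthalen-1-yl]acetate | CCOC(=O)C[C@H]1C2(OCCO2)CC[C@@H]3C(C)(C)C(Br)(Br)CC[C@]31C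
F4 | step 4 | 3-(3,3-diethoxypropyl)-2,4-dimethylphenol | CCOC(CCc1c(C)ccc(O)c1C)OCC
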